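**Retrosynthetic overview**

1. Target 18 ⇐ Mitsunobu O-allylation of 4-hydroxy-5-methylcoumarin 17 with E-allylic alcohol 15; the pyranone ring of 17 comes from acetophenone 16 and diethyl carbonate.
2. 15 ⇐ terminal alkyne 12 (Zr-catalysed methylalumination and hydroxymethylation fix the E trisubstituted alkene) ⇐ methyl ketone 10 ⇐ enone 9.
3. 9 ⇐ (S)-2,2,4-trimethylcyclohex-3-en-1-ol 6 + methyl vinyl ketone 7: one domino cis-oxypalladation/Heck step closes the O7 bridge, joins ring carbon C2 to the side-chain CH2 and sets C1 and C2 from the single carbinol centre.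
4. Enabling feature: C2 of the 7-oxabicyclo[2.2.1]heptane lies between the fully substituted C1 (methyl, O7) and C3 (gem-dimethyl), so a C2–Pd bond has no β-hydrogen. O7 spans C1 and C4 (1,4 across the carbocycle), so a cyclohexenol can close the bridge transannularly, as in the presumed biosynthetic capture of the C1 cation.
5. Ring order: carbocycle (from 4-methylanisole 1 by Birch reduction, gem-dimethylation, CBS reduction), then the oxygen bridge (key step); the coumarin lactone ring is made separately and attached last.

Key step: step 4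

Remark: the bicycle is numbered C1 (methyl-bearing bridgehead), C2 (side-chain carbon), C3 (gem-dimethyl carbon), C4 (bridgehead CH), C5, C6, O7. These are C4, C3, C2, C1, C6, C5 and the hydroxyl oxygen of cyclohexenol 6. In the target (1R,2S,4S) the side chain on C2 is exo, on the side of O7. Compounds 1, 7 and 16 are taken as commercial.

**Route**

Step 1
Reactants: 1 4-methylanisole
Product: 3 4-methylcyclohex-3-en-1-one, via 1-methoxy-4-methylcyclohexa-1,4-diene 2 (not isolated)
Conditions: Li, NH3(l), t-BuOH, THF, −78 to −33 °C; NH3 evaporated; then (CO2H)2, H2O/THF, rt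
Reagents that add atoms: water, O
Why: Birch reduction of the anisole should give the 2,5-dihydroanisole, and mild enol ether hydrolysis should give the β,γ-unsaturated ketone; any migration of the alkene into conjugation would be harmless because step 2 passes through the same dienolate from either isomer.

Step 2
Reactants: 3 4-methylcyclohex-3-en-1-one
Product: 5 2,2,4-trimethylcyclohex-3-en-1-one, via 2,4-dimethylcyclohex-3-en-1-one 4 (not isolated)
Conditions: t-BuOK (2.2 equiv), MeI (3 equiv), t-BuOH/THF, 0 °C to rt
Reagents that add atoms: iodomethane, CI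
Why: the extended thermodynamic potassium dienolate should be methylated twice at the α-carbon between carbonyl and alkene (deconjugative α,α-dialkylation of enones, as in the classical gem-dimethylation of steroidal enones), which builds the gem-dimethyl carbon and locks the alkene in the β,γ-position; no stereocentre is present.

Step 3
Reactants: 5 2,2,4-trimethylcyclohex-3-en-1-one
Product: 6 (S)-2,2,4-trimethylcyclohex-3-en-1-ol
Conditions: (R)-1-methyl-3,3-diphenyltetrahydro-1H,3H-pyrrolo[1,2-c][1,3,2]oxazaborole ((R)-Me-CBS, 0.2 equiv), catecholborane (1.5 equiv), toluene, −78 to −40 °C; aq. NaOH work-up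
Reagents that add atoms: none
Why: Corey–Bakshi–Shibata reduction of a ketone flanked by a quaternary carbon (large group) and a methylene (small group) is expected, by the usual model, to give the S carbinol with the R catalyst, and catecholborane should leave the trisubstituted alkene untouched at this temperature.

Step 4
Reactants: 6 (S)-2,2,4-trimethylcyclohex-3-en-1-ol; 7 methyl vinyl ketone
Product: 9 (E)-4-[(1R,2S,4S)-1,3,3-trimethyl-7-oxabicyclo[2.2.1]heptan-2-yl]but-3-en-2-one, via alkylpalladium trifluoroacetate 8 (not isolated)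
Conditions: Pd(OCOCF3)2 (10 mol %), p-benzoquinone (2 equiv), 7 (5 equiv), 4 Å MS, CH2Cl2, 25–40 °C, chloride-free
Reagents that add atoms: none
Why: Proposed new method: the hydroxyl of 6 exchanges onto divalent palladium and the alkoxide adds together with the metal to the same face of the ring alkene (cis-oxypalladation), forming the O7–C1 bond and an exo C2–Pd bond in 8; 8 then inserts methyl vinyl ketone at its CH2 terminus, β-hydride loss gives the E-enone, and benzoquinone returns zerovalent palladium to the divalent state. The closest known reaction type is the domino Wacker–Heck (oxypalladation–vinylation) reaction of alkenyl alcohols and alkenyl phenols with 1,1-disubstituted double bonds, in which a primary neopentyl-type alkylpalladium is trapped by an acrylate or enone; new here are the endocyclic trisubstituted alkene, the bridging closure and the secondary C–Pd bond. The one ring closed is the oxolane O7–C1–C6–C5–C4, by transannular 5-exo-trig attack of oxygen on C1 with the C1=C2 bond outside the forming ring, which turns the cyclohexene into the 7-oxabicyclo[2.2.1]heptane. C1 is set by the tether, because the oxygen on C4 can only reach the face of C1 on which it sits, and C2 is set by the cis course of the oxypalladation followed by insertion with retention at carbon, which leaves the new C–C bond exo, on the side of O7. The step needs cis- over trans-oxypalladation, for which chloride-free carboxylate conditions are chosen because they favour the alkoxide-insertion path, and it needs intermolecular capture of 8 to outrun its decay, which the substrate secures because C1 and C3 carry no hydrogen, so β-hydride elimination from 8 is impossible. Attack of oxygen on C2 is excluded because it would close an oxetane.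

Step 5
Reactants: 9 (E)-4-[(1R,2S,4S)-1,3,3-trimethyl-7-oxabicyclo[2.2.1]heptan-2-yl]but-3-en-2-one
Product: 10 4-[(1R,2S,4S)-1,3,3-trimethyl-7-oxabicyclo[2.2.1]heptan-2-yl]butan-2-one
Conditions: H2 (1 atm), 10% Pd/C, EtOAc, rt
Reagents that add atoms: none
Why: heterogeneous hydrogenation should saturate the conjugated disubstituted alkene while ketone and bridged ether stay intact, and no stereocentre is touched.

Step 6
Reactants: 10 4-[(1R,2S,4S)-1,3,3-trimethyl-7-oxabicyclo[2.2.1]heptan-2-yl]butan-2-one
Product: 12 (1R,2S,4S)-2-(but-3-yn-1-yl)-1,3,3-trimethyl-7-oxabicyclo[2.2.1]heptane, via enol diethyl phosphate 11 (not isolated)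
Conditions: LiN(i-Pr)2 (1.05 equiv), THF, −78 °C; ClP(O)(OEt)2, −78 °C to rt; then LiN(i-Pr)2 (2.3 equiv), −78 °C to rt; H2O
Reagents that add atoms: none
Why: kinetic deprotonation on the methyl side, O-phosphorylation and base-induced elimination of the terminal enol phosphate (the standard methyl ketone to terminal alkyne conversion) should give the alkyne without touching the base-stable bicycle.

Step 7
Reactants: 12 (1R,2S,4S)-2-(but-3-yn-1-yl)-1,3,3-trimethyl-7-oxabicyclo[2.2.1]heptane
Product: 15 (E)-3-methyl-5-[(1R,2S,4S)-1,3,3-trimethyl-7-oxabicyclo[2.2.1]heptan-2-yl]pent-2-en-1-ol, via alkenyldimethylalane 13 (not isolated), via lithium alkenyl(butyl)dimethylalanate 14 (not isolated)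
Conditions: Me3Al (2.5 equiv), Cp2ZrCl2 (0.25 equiv), CH2Cl2, 0 °C to rt; then n-BuLi, THF/hexane, −78 °C; (CH2O)n, −78 °C to rt; aq. work-up
Reagents that add atoms: trimethylaluminium, C[Al](C)C; paraformaldehyde (formaldehyde), C=O
Why: Negishi zirconium-catalysed carboalumination adds methyl and aluminium cis across the terminal alkyne with methyl on the internal carbon, and hydroxymethylation of the alanate proceeds with retention, so the E trisubstituted alkene should form stereospecifically.

Step 8
Reactants: 16 1-(2-hydroxy-6-methylphenyl)ethan-1-one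
Product: 17 4-hydroxy-5-methyl-2H-chromen-2-one
Conditions: NaH (3 equiv), (EtO)2CO, toluene, 110 °C; then aq. HCl
Reagents that add atoms: diethyl carbonate, CCOC(=O)OCC
Why: Claisen-type C-acylation of the ketone enolate by diethyl carbonate followed by lactonisation onto the phenoxide is the standard 4-hydroxycoumarin synthesis from 2-hydroxyacetophenones.

Step 9
Reactants: 15 (E)-3-methyl-5-[(1R,2S,4S)-1,3,3-trimethyl-7-oxabicyclo[2.2.1]heptan-2-yl]pent-2-en-1-ol; 17 4-hydroxy-5-methyl-2H-chromen-2-one
Product: 18 5-methyl-4-{[(2E)-3-methyl-5-[(1R,2S,4S)-1,3,3-trimethyl-7-oxabicyclo[2.2.1]heptan-2-yl]pent-2-en-1-yl]oxy}-2H-chromen-2-one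
Conditions: PPh3, i-PrO2CN=NCO2i-Pr, THF, 0 °C to rt
Reagents that add atoms: none
Why: Mitsunobu etherification, in which the acidic 4-hydroxyl (a vinylogous carboxylic acid) displaces the alkoxyphosphonium of the primary allylic alcohol by direct substitution, should keep the alkene geometry, and the low temperature avoids Claisen rearrangement of the 4-allyloxycoumarin.

**Compound list**

1 | 4-methylanisole | COc1ccc(C)cc1 | starting material
2 | 1-methoxy-4-methylcyclohexa-1,4-diene | COC1=CCC(C)=CC1 | intermediate (not isolated)
3 | 4-methylcyclohex-3-en-1-one | CC1=CCC(=O)CC1 | intermediate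
4 | 2,4-dimethylcyclohex-3-en-1-one (racemic) | CC1=CC(C)C(=O)CC1 | intermediate (not isolated)
5 | 2,2,4-trimethylcyclohex-3-en-1-one | CC1=CC(C)(C)C(=O)CC1 | intermediate
6 | (S)-2,2,4-trimethylcyclohex-3-en-1-ol | CC1=CC(C)(C)[C@@H](O)CC1 | intermediate
7 | methyl vinyl ketone (but-3-en-2-one) | CC(=O)C=C | starting material
8 | [(1R,2S,4S)-1,3,3-trimethyl-7-oxabicyclo[2.2.1]heptan-2-yl]palladium trifluoroacetate (Pd exo) | O=C(O[Pd][C@H]1C(C)(C)[C@@H]2CC[C@@]1(C)O2)C(F)(F)F | intermediate (not isolated)
9 | (E)-4-[(1R,2S,4S)-1,3,3-trimethyl-7-oxabicyclo[2.2.1]heptan-2-yl]but-3-en-2-one | CC(=O)/C=C/[C@H]1C(C)(C)[C@@H]2CC[C@@]1(C)O2 | intermediate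
10 | 4-[(1R,2S,4S)-1,3,3-trimethyl-7-oxabicyclo[2.2.1]heptan-2-yl]butan-2-one | CC(=O)CC[C@H]1C(C)(C)[C@@H]2CC[C@@]1(C)O2 | intermediate
11 | diethyl 4-[(1R,2S,4S)-1,3,3-trimethyl-7-oxabicyclo[2.2.1]heptan-2-yl]but-1-en-2-yl phosphate | C=C(CC[C@H]1C(C)(C)[C@@H]2CC[C@@]1(C)O2)OP(=O)(OCC)OCC | intermediate (not isolated)
12 | (1R,2S,4S)-2-(but-3-yn-1-yl)-1,3,3-trimethyl-7-oxabicyclo[2.2.1]heptane | C#CCC[C@H]1C(C)(C)[C@@H]2CC[C@@]1(C)O2 | intermediate
13 | dimethyl{(E)-2-methyl-4-[(1R,2S,4S)-1,3,3-trimethyl-7-oxabicyclo[2.2.1]heptan-2-yl]but-1-en-1-yl}alane | C/C(=C\[Al](C)C)CC[C@H]1C(C)(C)[C@@H]2CC[C@@]1(C)O2 | intermediate (not isolated)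
14 | lithium butyl(dimethyl){(E)-2-methyl-4-[(1R,2S,4S)-1,3,3-trimethyl-7-oxabicyclo[2.2.1]heptan-2-yl]but-1-en-1-yl}alanate | [Li+].CCCC[Al-](C)(C)/C=C(\C)CC[C@H]1C(C)(C)[C@@H]2CC[C@@]1(C)O2 | intermediate (not isolated)
15 | (E)-3-methyl-5-[(1R,2S,4S)-1,3,3-trimethyl-7-oxabicyclo[2.2.1]heptan-2-yl]pent-2-en-1-ol | C/C(=C\CO)CC[C@H]1C(C)(C)[C@@H]2CC[C@@]1(C)O2 | intermediate
16 | 1-(2-hydroxy-6-methylphenyl)ethan-1-one | CC(=O)c1c(C)cccc1O | starting material
17 | 4-hydroxy-5-methyl-2H-chromen-2-one | Cc1cccc2oc(=O)cc(O)c12 | intermediate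
18 | 5-methyl-4-{[(2E)-3-methyl-5-[(1R,2S,4S)-1,3,3-trimethyl-7-oxabicyclo[2.2.1]heptan-2-yl]pent-2-en-1-yl]oxy}-2H-chromen-2-one | C/C(=C\COc1cc(=O)oc2cccc(C)c12)CC[C@H]1C(C)(C)[C@@H]2CC[C@@]1(C)O2 | target

**Step count and risks**

Total step count: 9. Longest linear sequence: 8 (steps 1 to 7 and 9).

Steps most likely to fail:

Step 4 (proposed new method). Three processes threaten it:
- β-hydride loss from the palladium alkoxide would oxidise the carbinol back to ketone 5 (recyclable through step 3), or allylic C–H palladation could outrun the oxypalladation.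
- A trans course of the oxypalladation would put palladium on the endo face and give the C2 epimer.
- Insertion of the enone into the hindered secondary C–Pd bond may be too slow.

Fallback with known chemistry, setting out from 6 and returning at 10, so that step 5 is not needed. Iodoetherification of 6 (I2, NaHCO3, MeCN, 0 °C) should close the same bridge by Markovnikov trans addition and give (1R,2R,4S)-2-iodo-1,3,3-trimethyl-7-oxabicyclo[2.2.1]heptane F1. A radical Giese addition of F1 to 7 ((Me3Si)3SiH, AIBN, toluene, 80 °C) should then give 10. The planar C2 radical is expected to be attacked from the open exo face, so the configuration of the iodide does not matter.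

Step 7. Coordination of the aluminium reagent to O7 may slow the carbometalation, or Lewis-acid ionisation of the tertiary C1–O7 bond may open the bicycle. Fallback, setting out from 12 and returning at 15, with the same geometric control by a different mechanism:
- Hydroxymethylation of the lithium acetylide (n-BuLi, THF, −78 °C; (CH2O)n) should give 5-[(1R,2S,4S)-1,3,3-trimethyl-7-oxabicyclo[2.2.1]heptan-2-yl]pent-2-yn-1-ol F2.
- Alkoxide-directed trans-hydroalumination and iodination (NaAlH2(OCH2CH2OMe)2, THF, 0 °C to rt; I2, −78 °C) should give (Z)-3-iodo-5-[(1R,2S,4S)-1,3,3-trimethyl-7-oxabicyclo[2.2.1]heptan-2-yl]pent-2-en-1-ol F3.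
- Methylation with Me2CuLi (Et2O, 0 °C) with retention should give 15.

Step 9. Alkylation of the ambident hydroxycoumarin at the lactone oxygen (2-alkoxychromone) or at C3 may compete, the peri methyl group slows attack through the 4-oxygen, and the product can undergo Claisen rearrangement if warmed. Fallback, setting out from 17 (with 15) and returning at 18, with the roles of the partners reversed. POCl3, Et3N, MeCN at reflux should convert 17 into 4-chloro-5-methyl-2H-chromen-2-one F4. The sodium alkoxide of 15 (NaH, THF, 0 °C to rt) should then displace chloride at C4 by addition–elimination, which forms the ring-carbon–oxygen bond and removes the O- versus C-alkylation question.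

**Further compounds**

F1 | step 4 | (1R,2R,4S)-2-iodo-1,3,3-trimethyl-7-oxabicyclo[2.2.1]heptane (iodine endo) | I[C@@H]1C(C)(C)[C@@H]2CC[C@@]1(C)O2
F2 | step 7 | 5-[(1R,2S,4S)-1,3,3-trimethyl-7-oxabicyclo[2.2.1]heptan-2-yl]pent-2-yn-1-ol | OCC#CCC[C@H]1C(C)(C)[C@@H]2CC[C@@]1(C)O2
F3 | step 7 | (Z)-3-iodo-5-[(1R,2S,4S)-1,3,3-trimethyl-7-oxabicyclo[2.2.1]heptan-2-yl]pent-2-en-1-ol | OC/C=C(\I)CC[C@H]1C(C)(C)[C@@H]2CC[C@@]1(C)O2
F4 | step 9 | 4-chloro-5-methyl-2H-chromen-2-one | Cc1cccc2oc(=O)cc(Cl)c12
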